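The turn is my unit (the usual word is turnover): one passage of free catalyst through catalyst intermediate A and catalyst intermediate B, which takes one substrate and leaves one target.

| setting | Monday's | Saturday's | Sunday's | flask |
|---|---|---|---|---|
| substrate | 5 mM | 7.5 mM | 10 mM | 10 mM |
| free catalyst | 20 mol% (in portions, 4) | 20 mol% (in portions, 4) | 30 mol% (in portions, 4) | 20 mol% (in portions, 4) |
| remark | run made earlier; portions every 1.5 s | run made earlier; portions every 1.5 s | run made earlier; portions every 1.5 s | the portions of free catalyst follow each other after 1.5 s, the first at the start |
| time |  |  |  | 3.0 min |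

| run | time / s | target / % | side product / % |
|---|---|---|---|
| Monday's | 10.0 | 62.1 | 14.7 |
| Monday's | 15.0 | 79.8 | 18.1 |
| Monday's | 25.0 | 82.3 | 17.5 |
| Monday's | 40.0 | 81.7 | 17.5 |
| Monday's | 60.0 | 82.7 | 17.1 |
| Monday's | 120 | 82.0 | 17.6 |
| Saturday's | 10.0 | 63.8 | 18.8 |
| Saturday's | 20.0 | 79.4 | 20.0 |
| Saturday's | 40.0 | 80.3 | 20.0 |
| Saturday's | 60.0 | 79.3 | 20.0 |
| Saturday's | 80.0 | 80.2 | 20.5 |
| Saturday's | 120 | 79.4 | 20.5 |
| Sunday's | 20.0 | 84.5 | 14.6 |
| Sunday's | 40.0 | 84.5 | 15.7 |
| Sunday's | 60.0 | 85.0 | 14.6 |
| Sunday's | 80.0 | 84.8 | 15.7 |
| Sunday's | 120 | 84.2 | 15.2 |

(each reading ± 0.3 percentage points)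

- percentages count the substrate that a species holds: one idle adduct or side product counts as two
- target is meant together with its idle adduct
- steps under discussion: catalyst intermediate B -> free catalyst + target; substrate + target <-> idle adduct; catalyst intermediate A <-> catalyst intermediate B; substrate + free catalyst -> catalyst intermediate A; substrate + target -> side product
- in an amount of target, one idle adduct counts as one target

- target at 3.0 min, in percent of the substrate charged
- side product at 3.0 min, in percent of the substrate charged

Free catalyst is the smaller charge, so I write its balance in turns. A side product holds one target and one further substrate but counts two, so the turns made, as a share of the substrate charged, are target plus half the side product. Dividing by the loading gives turns per catalyst.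

Sunday's run shares the flask's 10 mM of substrate, so I average its rows: target 84.6 %, side product 15.2 %. Together they make 99.8 %, so Sunday's substrate ended in these two, and each catalyst made 3.07 turns.

I carry the side toll, the side product per turn of a catalyst, which Sunday's readings put at 4.93 %. But the flask's turns depend on its own side product: side product is the toll times the turns, and the turns are the whole charge less half the side product, over the loading. Holding the toll at this substrate level, I get 22.0 % side product and 78.0 % target.

The forecast says 77.6 % target (76.4 % to 78.8 %) and 22.3 % side product (21.2 % to 23.5 %), a little apart from my figures, on the ground that “Side product falls about inversely with catalyst loading”.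

    catalyst intermediate B → free catalyst + target (k = 4.78 s⁻¹)
    substrate + target ⇌ idle adduct, settled at all times (K = 85.5 M⁻¹)
    catalyst intermediate A ⇌ catalyst intermediate B (K = 0.282, k = 1.57 s⁻¹)
    substrate + free catalyst → catalyst intermediate A (k = 983 M⁻¹ s⁻¹)
    substrate + target → side product (k = 21.1 M⁻¹ s⁻¹)

The flask gives 78.0 % target and 22.0 % side product. Side product already stands at 22.0 % after 0.600 min, and a tenfold time changes nothing. The toll of this flask comes to 4.94 %. A run of this recipe would fall outside the forecast's range for side product with a toll below 4.74 % or above 5.33 %. The neighbour with 5 mol% of free catalyst ends at 54.7 % side product and 45.3 % target, and its toll comes to 3.77 %, smaller than this flask's.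

The earlier runs and the new flask come from a simulation from invented constants, noise included.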